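**Retrosynthetic overview**
- The tertiary carbinol C–O bond and the (E)-alkene are formed last, by a Mislow–Evans [2,3]-sigmatropic rearrangement of an (E)-allylic sulfoxide that already carries both acetates; chirality is transferred from the sulfur-bearing carbon.
- That carbon is set from the glycerate-derived centre: Felkin reduction of an enone gives the syn allylic alcohol, which is converted to the sulfide with inversion.
- The enone comes from Negishi carboalumination of a ring alkyne and addition to (R)-2,2,5,5-tetramethyl-1,3-dioxolane-4-carbaldehyde, made from methyl (S)-glycerate acetonide.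
- The ring alkyne comes from (S)-carvone: a cuprate addition/aldol sets the vicinal tertiary and quaternary centres trans, the ring carbonyl is deleted, and the acetyl-bearing carbon is equilibrated to equatorial.
- No ring is formed; the only carbocycle is the cyclohexane bought with carvone.

Assumption: (S)-(+)-carvone and methyl (S)-2,2-dimethyl-1,3-dioxolane-4-carboxylate are taken as the cheap commercial chiral starting materials; all reagents are commercial. The route is designed on paper from known reaction types and has not been run.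

**Step 1**
Reactants: 1 (S)-(+)-carvone
Product: 2 (5S)-5-acetyl-2-methylcyclohex-2-en-1-one
Conditions: O3, CH2Cl2/MeOH, −78 °C; then Me2S, −78 °C to rt
Reagents that add atoms: ozone, [O-][O+]=O
Why: Chemoselective ozonolysis cleaves the electron-rich 1,1-disubstituted alkene much faster than the electron-poor enone double bond, and the C5 stereocentre is untouched.

**Step 2**
Reactants: 2 (5S)-5-acetyl-2-methylcyclohex-2-en-1-one
Product: 3 (5S)-2-methyl-5-(2-methyl-1,3-dioxolan-2-yl)cyclohex-2-en-1-one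
Conditions: (TMSOCH2)2, TMSOTf (cat.), CH2Cl2, −78 to −20 °C
Reagents that add atoms: 1,2-bis(trimethylsilyloxy)ethane, C[Si](C)(C)OCCO[Si](C)(C)C
Why: Noyori ketalisation under aprotic conditions protects the saturated methyl ketone in preference to the conjugated enone carbonyl and does not enolise the adjacent stereocentre.

**Step 3**
Reactants: 3 (5S)-2-methyl-5-(2-methyl-1,3-dioxolan-2-yl)cyclohex-2-en-1-one
Product: 5 (2S,3R,5S)-2-(1-hydroxyethyl)-2-methyl-5-(2-methyl-1,3-dioxolan-2-yl)-3-(prop-1-en-2-yl)cyclohexan-1-one (carbinol epimers), via bromomagnesium enolate 4 (not isolated)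
Conditions: isopropenylMgBr, CuBr·SMe2 (10 mol %), THF, −78 to −40 °C; then CH3CHO, −78 °C; aqueous work-up
Reagents that add atoms: isopropenylmagnesium bromide, C=C(C)[Mg]Br; acetaldehyde, CC=O
Why: Copper-catalysed conjugate addition delivers the isopropenyl group axially, anti to the C5 substituent, and the enolate then undergoes an aldol reaction anti to the new C3 group, so the quaternary centre is set 2,3-trans; the carbinol centre is removed in step 4.

**Step 4**
Reactants: 5 (2S,3R,5S)-2-(1-hydroxyethyl)-2-methyl-5-(2-methyl-1,3-dioxolan-2-yl)-3-(prop-1-en-2-yl)cyclohexan-1-one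
Product: 6 (2R,3R,5S)-2-ethenyl-2-methyl-5-(2-methyl-1,3-dioxolan-2-yl)-3-(prop-1-en-2-yl)cyclohexan-1-one
Conditions: Martin sulfurane Ph2S[OC(CF3)2Ph]2, CH2Cl2, 0 °C to rt
Reagents that add atoms: none
Why: Martin sulfurane dehydration (E2) of the neopentylic secondary alcohol can only remove a methyl hydrogen, which gives the terminal vinyl group on the quaternary carbon.

**Step 5**
Reactants: 6 (2R,3R,5S)-2-ethenyl-2-methyl-5-(2-methyl-1,3-dioxolan-2-yl)-3-(prop-1-en-2-yl)cyclohexan-1-one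
Product: 8 2-[(1R,3R,4R)-4-ethenyl-4-methyl-3-(prop-1-en-2-yl)cyclohexyl]-2-methyl-1,3-dioxolane, via silylhydrazone 7 (not isolated)
Conditions: TBSNHNHTBS, Sc(OTf)3 (0.01 mol %), neat, 100 °C; then KOtBu, t-BuOH, DMSO, 23 to 80 °C
Reagents that add atoms: none
Why: The Myers silylhydrazone variant of the Wolff–Kishner reduction removes the hindered ring carbonyl by an anionic path below 100 °C, which avoids radical 1,2-vinyl migration and Cope scrambling of the 1,5-diene; no stereocentre is involved.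

**Step 6**
Reactants: 8 2-[(1R,3R,4R)-4-ethenyl-4-methyl-3-(prop-1-en-2-yl)cyclohexyl]-2-methyl-1,3-dioxolane
Product: 10 1-[(1S,3R,4R)-4-ethenyl-4-methyl-3-(prop-1-en-2-yl)cyclohexyl]ethan-1-one, via C1-epimeric methyl ketone 9 (not isolated)
Conditions: 1 M HCl, THF, rt; then NaOMe (cat.), MeOH, rt (equilibrium about 9:1, chromatography, minor epimer re-equilibrated)
Reagents that add atoms: water, O
Why: Ketal hydrolysis followed by enolate epimerisation moves the acetyl group from axial to equatorial, cis to the fixed isopropenyl group, so this centre is set under thermodynamic control by the centres made in step 3.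

**Step 7**
Reactants: 10 1-[(1S,3R,4R)-4-ethenyl-4-methyl-3-(prop-1-en-2-yl)cyclohexyl]ethan-1-one
Product: 12 (1R,2R,4S)-1-ethenyl-4-ethynyl-1-methyl-2-(prop-1-en-2-yl)cyclohexane, via enol phosphate 11 (not isolated)
Conditions: LiN(iPr)2, THF, −78 °C; ClP(O)(OEt)2, −78 °C to rt; LiN(iPr)2 (2.3 equiv), −78 °C to rt
Reagents that add atoms: none
Why: Negishi's methyl ketone to alkyne protocol (kinetic enolate, enol phosphate, E2 elimination) deprotonates only the methyl group at −78 °C, so the ring stereocentre is not enolised.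

**Step 8**
Reactants: 13 methyl (S)-2,2-dimethyl-1,3-dioxolane-4-carboxylate
Product: 14 2-[(4S)-2,2-dimethyl-1,3-dioxolan-4-yl]propan-2-ol
Conditions: MeMgBr (3 equiv), THF, 0 °C to rt
Reagents that add atoms: methylmagnesium bromide, C[Mg]Br
Why: Double Grignard addition to the ester gives the tertiary alcohol with the α-alkoxy stereocentre retained.

**Step 9**
Reactants: 14 2-[(4S)-2,2-dimethyl-1,3-dioxolan-4-yl]propan-2-ol
Product: 15 [(4S)-2,2,5,5-tetramethyl-1,3-dioxolan-4-yl]methanol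
Conditions: p-TsOH·H2O (5 mol %), acetone, rt; Et3N quench (14 recycled)
Reagents that add atoms: none
Why: Acid-catalysed acetonide migration (transketalisation) equilibrates towards the more substituted dioxolane and frees the primary hydroxyl; the stereocentre is not involved.

**Step 10**
Reactants: 15 [(4S)-2,2,5,5-tetramethyl-1,3-dioxolan-4-yl]methanol
Product: 16 (4R)-2,2,5,5-tetramethyl-1,3-dioxolane-4-carbaldehyde
Conditions: Dess–Martin periodinane, CH2Cl2, 0 °C to rt
Reagents that add atoms: none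
Why: Dess–Martin oxidation gives the aldehyde under non-basic conditions that do not epimerise the α-alkoxy centre (the descriptor changes by priority only).

**Step 11**
Reactants: 12 (1R,2R,4S)-1-ethenyl-4-ethynyl-1-methyl-2-(prop-1-en-2-yl)cyclohexane; 16 (4R)-2,2,5,5-tetramethyl-1,3-dioxolane-4-carbaldehyde
Product: 19 (2E)-3-[(1S,3R,4R)-4-ethenyl-4-methyl-3-(prop-1-en-2-yl)cyclohexyl]-1-[(4S)-2,2,5,5-tetramethyl-1,3-dioxolan-4-yl]but-2-en-1-ol (carbinol epimers), via alkenylalane 17 (not isolated), via lithium alkenylaluminate 18 (not isolated)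
Conditions: AlMe3 (2.5 equiv), Cp2ZrCl2 (0.25 equiv), CH2Cl2, 0 °C to rt; evaporate; MeLi, THF, −78 °C; then 16, −78 to 0 °C; aq. potassium sodium tartrate
Reagents that add atoms: trimethylaluminium, C[Al](C)C
Why: Negishi zirconium-catalysed carboalumination adds methyl and aluminium syn across the terminal alkyne (much faster than across the hindered alkenes), giving the (E)-trisubstituted alkenyl metal, whose ate complex adds to the aldehyde; the new carbinol centre is erased in step 12.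

**Step 12**
Reactants: 19 (2E)-3-[(1S,3R,4R)-4-ethenyl-4-methyl-3-(prop-1-en-2-yl)cyclohexyl]-1-[(4S)-2,2,5,5-tetramethyl-1,3-dioxolan-4-yl]but-2-en-1-ol
Product: 20 (2E)-3-[(1S,3R,4R)-4-ethenyl-4-methyl-3-(prop-1-en-2-yl)cyclohexyl]-1-[(4R)-2,2,5,5-tetramethyl-1,3-dioxolan-4-yl]but-2-en-1-one
Conditions: Dess–Martin periodinane, CH2Cl2, 0 °C to rt
Reagents that add atoms: none
Why: Dess–Martin oxidation converges both carbinol epimers on a single enone.

**Step 13**
Reactants: 20 (2E)-3-[(1S,3R,4R)-4-ethenyl-4-methyl-3-(prop-1-en-2-yl)cyclohexyl]-1-[(4R)-2,2,5,5-tetramethyl-1,3-dioxolan-4-yl]but-2-en-1-one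
Product: 21 (1R,2E)-3-[(1S,3R,4R)-4-ethenyl-4-methyl-3-(prop-1-en-2-yl)cyclohexyl]-1-[(4S)-2,2,5,5-tetramethyl-1,3-dioxolan-4-yl]but-2-en-1-ol
Conditions: LiBH(s-Bu)3, THF, −78 °C; aqueous work-up
Reagents that add atoms: none
Why: Felkin–Anh (Cornforth) 1,2-reduction by the bulky non-chelating hydride, anti to the dioxolane C–O bond and the gem-dimethyl carbon, gives the syn alcohol, so the carbinol centre is set by the glycerate-derived centre.

**Step 14**
Reactants: 21 (1R,2E)-3-[(1S,3R,4R)-4-ethenyl-4-methyl-3-(prop-1-en-2-yl)cyclohexyl]-1-[(4S)-2,2,5,5-tetramethyl-1,3-dioxolan-4-yl]but-2-en-1-ol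
Product: 22 {[(1S,2E)-3-[(1S,3R,4R)-4-ethenyl-4-methyl-3-(prop-1-en-2-yl)cyclohexyl]-1-[(4R)-2,2,5,5-tetramethyl-1,3-dioxolan-4-yl]but-2-en-1-yl]sulfanyl}benzene
Conditions: N-(phenylsulfanyl)succinimide, PBu3, benzene, rt
Reagents that add atoms: N-(phenylsulfanyl)succinimide, O=C1CCC(=O)N1Sc1ccccc1
Why: Walker–Hata thioetherification (alkoxyphosphonium displaced by thiolate, SN2) replaces OH by SPh with inversion, which puts sulfur on the face from which oxygen is delivered in step 16.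

**Step 15**
Reactants: 22 {[(1S,2E)-3-[(1S,3R,4R)-4-ethenyl-4-methyl-3-(prop-1-en-2-yl)cyclohexyl]-1-[(4R)-2,2,5,5-tetramethyl-1,3-dioxolan-4-yl]but-2-en-1-yl]sulfanyl}benzene
Product: 24 (3R,4S,5E)-6-[(1S,3R,4R)-4-ethenyl-4-methyl-3-(prop-1-en-2-yl)cyclohexyl]-2-methyl-4-(phenylsulfanyl)hept-5-ene-2,3-diyl diacetate, via diol 23 (not isolated)
Conditions: 80% aq. AcOH, 40 °C; concentrate (toluene azeotrope); Ac2O, Et3N, DMAP, CH2Cl2, 40 °C
Reagents that add atoms: acetic anhydride, CC(=O)OC(C)=O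
Why: Mild acid hydrolysis removes the acetonide and DMAP-catalysed (Steglich-type) acylation esterifies both the secondary and the tertiary hydroxyl while the sulfide and all stereocentres are untouched.

**Step 16**
Reactants: 24 (3R,4S,5E)-6-[(1S,3R,4R)-4-ethenyl-4-methyl-3-(prop-1-en-2-yl)cyclohexyl]-2-methyl-4-(phenylsulfanyl)hept-5-ene-2,3-diyl diacetate
Product: 27 (3S,4E,6S)-6-[(1S,3R,4R)-4-ethenyl-4-methyl-3-(prop-1-en-2-yl)cyclohexyl]-6-hydroxy-2-methylhept-4-ene-2,3-diyl diacetate (the target), via sulfoxide 25 (not isolated), via sulfenate ester 26 (not isolated)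
Conditions: mCPBA (1.0 equiv), CH2Cl2, −78 °C; then P(OMe)3, MeOH, −78 to 40 °C
Reagents that add atoms: 3-chloroperoxybenzoic acid, OOC(=O)c1cccc(Cl)c1
Why: Chemoselective S-oxidation is followed by the Mislow–Evans [2,3]-sigmatropic rearrangement, which delivers oxygen suprafacially to the trisubstituted alkene terminus through the envelope transition state with hydrogen inside (1,3-allylic strain); trapping by the thiophile gives the tertiary (S)-carbinol and the (E)-alkene by chirality transfer from the sulfur-bearing carbon.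

**Compound list**
1 | (S)-(+)-carvone | CC1=CC[C@@H](CC1=O)C(C)=C | starting material
2 | (5S)-5-acetyl-2-methylcyclohex-2-en-1-one | CC1=CC[C@@H](CC1=O)C(C)=O | intermediate
3 | (5S)-2-methyl-5-(2-methyl-1,3-dioxolan-2-yl)cyclohex-2-en-1-one | CC1=CC[C@@H](CC1=O)C2(C)OCCO2 | intermediate
4 | bromomagnesium (3R,5S)-2-methyl-5-(2-methyl-1,3-dioxolan-2-yl)-3-(prop-1-en-2-yl)cyclohex-1-en-1-olate | Br[Mg]OC1=C(C)[C@@H](C(C)=C)C[C@H](C2(C)OCCO2)C1 | intermediate
5 | (2S,3R,5S)-2-(1-hydroxyethyl)-2-methyl-5-(2-methyl-1,3-dioxolan-2-yl)-3-(prop-1-en-2-yl)cyclohexan-1-one (carbinol epimers) | O=C1[C@](C)(C(C)O)[C@@H](C(C)=C)C[C@H](C2(C)OCCO2)C1 | intermediate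
6 | (2R,3R,5S)-2-ethenyl-2-methyl-5-(2-methyl-1,3-dioxolan-2-yl)-3-(prop-1-en-2-yl)cyclohexan-1-one | O=C1[C@](C)(C=C)[C@@H](C(C)=C)C[C@H](C2(C)OCCO2)C1 | intermediate
7 | 1-(tert-butyldimethylsilyl)-2-[(2R,3R,5S)-2-ethenyl-2-methyl-5-(2-methyl-1,3-dioxolan-2-yl)-3-(prop-1-en-2-yl)cyclohexylidene]hydrazine | CC(C)(C)[Si](C)(C)NN=C1[C@](C)(C=C)[C@@H](C(C)=C)C[C@H](C2(C)OCCO2)C1 | intermediate
8 | 2-[(1R,3R,4R)-4-ethenyl-4-methyl-3-(prop-1-en-2-yl)cyclohexyl]-2-methyl-1,3-dioxolane | CC1(OCCO1)[C@@H]2CC[C@](C)(C=C)[C@@H](C(C)=C)C2 | intermediate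
9 | 1-[(1R,3R,4R)-4-ethenyl-4-methyl-3-(prop-1-en-2-yl)cyclohexyl]ethan-1-one | CC(=O)[C@@H]1CC[C@](C)(C=C)[C@@H](C(C)=C)C1 | intermediate
10 | 1-[(1S,3R,4R)-4-ethenyl-4-methyl-3-(prop-1-en-2-yl)cyclohexyl]ethan-1-one | CC(=O)[C@H]1CC[C@](C)(C=C)[C@@H](C(C)=C)C1 | intermediate
11 | diethyl 1-[(1S,3R,4R)-4-ethenyl-4-methyl-3-(prop-1-en-2-yl)cyclohexyl]ethenyl phosphate | C=C(OP(=O)(OCC)OCC)[C@H]1CC[C@](C)(C=C)[C@@H](C(C)=C)C1 | intermediate
12 | (1R,2R,4S)-1-ethenyl-4-ethynyl-1-methyl-2-(prop-1-en-2-yl)cyclohexane | C#C[C@H]1CC[C@](C)(C=C)[C@@H](C(C)=C)C1 | intermediate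
13 | methyl (S)-2,2-dimethyl-1,3-dioxolane-4-carboxylate | COC(=O)[C@@H]1COC(C)(C)O1 | starting material
14 | 2-[(4S)-2,2-dimethyl-1,3-dioxolan-4-yl]propan-2-ol | CC(C)(O)[C@@H]1COC(C)(C)O1 | intermediate
15 | [(4S)-2,2,5,5-tetramethyl-1,3-dioxolan-4-yl]methanol | OC[C@@H]1OC(C)(C)OC1(C)C | intermediate
16 | (4R)-2,2,5,5-tetramethyl-1,3-dioxolane-4-carbaldehyde | O=C[C@@H]1OC(C)(C)OC1(C)C | intermediate
17 | [(1E)-2-[(1S,3R,4R)-4-ethenyl-4-methyl-3-(prop-1-en-2-yl)cyclohexyl]prop-1-en-1-yl]dimethylalumane | C[Al](C)/C=C(\C)[C@H]1CC[C@](C)(C=C)[C@@H](C(C)=C)C1 | intermediate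
18 | lithium [(1E)-2-[(1S,3R,4R)-4-ethenyl-4-methyl-3-(prop-1-en-2-yl)cyclohexyl]prop-1-en-1-yl]trimethylaluminate | [Li+].C[Al-](C)(C)/C=C(\C)[C@H]1CC[C@](C)(C=C)[C@@H](C(C)=C)C1 | intermediate
19 | (2E)-3-[(1S,3R,4R)-4-ethenyl-4-methyl-3-(prop-1-en-2-yl)cyclohexyl]-1-[(4S)-2,2,5,5-tetramethyl-1,3-dioxolan-4-yl]but-2-en-1-ol (carbinol epimers) | C/C(=C\C(O)[C@@H]1OC(C)(C)OC1(C)C)[C@H]2CC[C@](C)(C=C)[C@@H](C(C)=C)C2 | intermediate
20 | (2E)-3-[(1S,3R,4R)-4-ethenyl-4-methyl-3-(prop-1-en-2-yl)cyclohexyl]-1-[(4R)-2,2,5,5-tetramethyl-1,3-dioxolan-4-yl]but-2-en-1-one | C/C(=C\C(=O)[C@@H]1OC(C)(C)OC1(C)C)[C@H]2CC[C@](C)(C=C)[C@@H](C(C)=C)C2 | intermediate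
21 | (1R,2E)-3-[(1S,3R,4R)-4-ethenyl-4-methyl-3-(prop-1-en-2-yl)cyclohexyl]-1-[(4S)-2,2,5,5-tetramethyl-1,3-dioxolan-4-yl]but-2-en-1-ol | C/C(=C\[C@@H](O)[C@@H]1OC(C)(C)OC1(C)C)[C@H]2CC[C@](C)(C=C)[C@@H](C(C)=C)C2 | intermediate
22 | {[(1S,2E)-3-[(1S,3R,4R)-4-ethenyl-4-methyl-3-(prop-1-en-2-yl)cyclohexyl]-1-[(4R)-2,2,5,5-tetramethyl-1,3-dioxolan-4-yl]but-2-en-1-yl]sulfanyl}benzene | C/C(=C\[C@H](Sc1ccccc1)[C@@H]2OC(C)(C)OC2(C)C)[C@H]3CC[C@](C)(C=C)[C@@H](C(C)=C)C3 | intermediate
23 | (3R,4S,5E)-6-[(1S,3R,4R)-4-ethenyl-4-methyl-3-(prop-1-en-2-yl)cyclohexyl]-2-methyl-4-(phenylsulfanyl)hept-5-ene-2,3-diol | C/C(=C\[C@H](Sc1ccccc1)[C@H](O)C(C)(C)O)[C@H]2CC[C@](C)(C=C)[C@@H](C(C)=C)C2 | intermediate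
24 | (3R,4S,5E)-6-[(1S,3R,4R)-4-ethenyl-4-methyl-3-(prop-1-en-2-yl)cyclohexyl]-2-methyl-4-(phenylsulfanyl)hept-5-ene-2,3-diyl diacetate | C/C(=C\[C@H](Sc1ccccc1)[C@H](OC(C)=O)C(C)(C)OC(C)=O)[C@H]2CC[C@](C)(C=C)[C@@H](C(C)=C)C2 | intermediate
25 | (3R,4S,5E)-4-(benzenesulfinyl)-6-[(1S,3R,4R)-4-ethenyl-4-methyl-3-(prop-1-en-2-yl)cyclohexyl]-2-methylhept-5-ene-2,3-diyl diacetate (sulfur epimers) | C/C(=C\[C@H](S(=O)c1ccccc1)[C@H](OC(C)=O)C(C)(C)OC(C)=O)[C@H]2CC[C@](C)(C=C)[C@@H](C(C)=C)C2 | intermediate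
26 | (3S,4E,6S)-6-[(1S,3R,4R)-4-ethenyl-4-methyl-3-(prop-1-en-2-yl)cyclohexyl]-2-methyl-6-[(phenylsulfanyl)oxy]hept-4-ene-2,3-diyl diacetate | C=C[C@@]1(C)CC[C@H]([C@](C)(OSc2ccccc2)/C=C/[C@H](OC(C)=O)C(C)(C)OC(C)=O)C[C@@H]1C(=C)C | intermediate
27 | (3S,4E,6S)-6-[(1S,3R,4R)-4-ethenyl-4-methyl-3-(prop-1-en-2-yl)cyclohexyl]-6-hydroxy-2-methylhept-4-ene-2,3-diyl diacetate | C=C[C@@]1(C)CC[C@H]([C@](C)(O)/C=C/[C@H](OC(C)=O)C(C)(C)OC(C)=O)C[C@@H]1C(=C)C | target

**Step count**
Total: 16 steps. Longest linear sequence: 13 steps (steps 1–7 and 11–16, from 1).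

**Steps most likely to fail, with fallbacks**

Step 5 (deoxygenation of the hindered ketone next to the vinyl-bearing quaternary carbon). Hydrazone formation may stall, or the base may isomerise an isopropenyl group. The fallback sets out from 6 and replaces carbonyl reduction by radical deoxygenation. NaBH4 in MeOH gives the cyclohexanol F1; NaH, CS2 and then MeI give the S-methyl xanthate F2. Barton–McCombie reduction with Bu3SnH (1 M or higher) and AIBN in toluene at 80 °C then gives 8; the high stannane concentration is needed so that hydrogen transfer outruns 3-exo closure onto the neighbouring vinyl group. The route is rejoined at 8.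

Step 9 (acetonide migration). The equilibrium may not favour the tetramethyldioxolane enough to be practical. The fallback sets out from 14 and installs the internal acetonide by protecting-group control instead of equilibration. Aqueous AcOH gives the triol F3; TBDPSCl and imidazole silylate only the primary hydroxyl to give the silyl ether diol F4. 2-Methoxypropene with pyridinium tosylate closes the acetonide on the secondary/tertiary diol to give the silyl ether acetonide F5, and Bu4NF releases 15. The route is rejoined at 15.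

Step 14 (SN2 thioetherification at a hindered allylic carbinol that can ionise to a tertiary allyl cation). Ionisation or SN2′ attack would erode the configuration at the sulfur-bearing carbon. The fallback sets out from 12 and 15 and makes the C–S centre during the fragment coupling, which also bypasses steps 10–13. PhSSPh and PBu3 convert 15 to the primary sulfide F6, and N-chlorosuccinimide in CH2Cl2 gives the α-chloro sulfide F7. Alkenylalane 17, generated from 12 as in step 11, then alkenylates the thionium ion derived from F7 at −78 to 0 °C. Felkin–Anh addition anti to the dioxolane C–O bond is expected to give 22 directly, though the selectivity is unproven. The route is rejoined at 22.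

**Further compounds**
F1 | step 5 | (2R,3R,5S)-2-ethenyl-2-methyl-5-(2-methyl-1,3-dioxolan-2-yl)-3-(prop-1-en-2-yl)cyclohexan-1-ol (carbinol epimers) | OC1[C@](C)(C=C)[C@@H](C(C)=C)C[C@H](C2(C)OCCO2)C1
F2 | step 5 | O-[(2R,3R,5S)-2-ethenyl-2-methyl-5-(2-methyl-1,3-dioxolan-2-yl)-3-(prop-1-en-2-yl)cyclohexyl] S-methyl carbonodithioate | CSC(=S)OC1[C@](C)(C=C)[C@@H](C(C)=C)C[C@H](C2(C)OCCO2)C1
F3 | step 9 | (2S)-3-methylbutane-1,2,3-triol | OC[C@H](O)C(C)(C)O
F4 | step 9 | (2S)-1-[(tert-butyldiphenylsilyl)oxy]-3-methylbutane-2,3-diol | CC(C)(C)[Si](OC[C@H](O)C(C)(C)O)(c1ccccc1)c1ccccc1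
F5 | step 9 | tert-butyldiphenyl{[(4S)-2,2,5,5-tetramethyl-1,3-dioxolan-4-yl]methoxy}silane | CC(C)(C)[Si](OC[C@@H]1OC(C)(C)OC1(C)C)(c2ccccc2)c2ccccc2
F6 | step 14 | (4R)-2,2,5,5-tetramethyl-4-[(phenylsulfanyl)methyl]-1,3-dioxolane | C(Sc1ccccc1)[C@@H]1OC(C)(C)OC1(C)C
F7 | step 14 | (4R)-4-[chloro(phenylsulfanyl)methyl]-2,2,5,5-tetramethyl-1,3-dioxolane (epimers at the chlorinated carbon) | ClC(Sc1ccccc1)[C@@H]1OC(C)(C)OC1(C)C
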